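**Assumption:** 1-(2,6-dihydroxy-4-methoxyphenyl)ethan-1-one, (E)-4-methylpent-2-enal and 6-methylhept-5-en-2-one are taken as catalogue chemicals. The target is numbered as a spiro[5.5]undecane (C6 spiro, C7 = CH2, C8=C9 the ring B alkene, C11 bearing isopropyl), which makes it (6R,11S).

## Retrosynthetic overview

- Ring B is closed last by a one-pot Michael/Wittig spiroannulation that makes C6–C7 and C8=C9 from a dione aldehyde and a 1-(triphenylphosphonio)vinyl salt derived from 6-methylhept-5-en-2-one.
- That salt is an α-cation (enolonium-type) equivalent of the ketone: its former α-methyl carbon is bonded to the dione carbon C6 (two innate donors), and the ylide left on the former carbonyl carbon olefinates the aldehyde carbon (two innate acceptors).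
- C6–C11 and the C11 stereocentre come from an iminium-catalysed Michael addition of the cyclic 1,3-dione to (E)-4-methylpent-2-enal.
- Ring A is the benzene ring of the acetophenone, dearomatised by three C-methylations; the 4-methoxy group fixes the enol ether and the acetyl group blocks C6 until it is cleaved.
- Ring order: ring A (from the arene) first, ring B last; the stepwise bond order fixes the ring B regiochemistry.

## Route

**Step 1**
Reactants: 1 1-(2,6-dihydroxy-4-methoxyphenyl)ethan-1-one; 2 iodomethane
Product: 3 2-acetyl-5-methoxy-4,6,6-trimethylcyclohex-4-ene-1,3-dione (enolised triketone)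
Conditions: NaOMe (3.3 equiv), MeI (4 equiv), MeOH, 0 °C to 65 °C
Reagents that add atoms: iodomethane, CI
Why: Alkylative dearomatisation (C-methylation of the phloroglucinol-type phenoxide at the two free ring carbons) stops cleanly after three methyl groups because the methoxy-bearing carbon cannot become a ketone, which places the enol ether between CMe2 and CMe as in the target.

**Step 2**
Reactants: 3 2-acetyl-5-methoxy-4,6,6-trimethylcyclohex-4-ene-1,3-dione
Product: 6 5-methoxy-4,6,6-trimethylcyclohex-4-ene-1,3-dione, via bromo triketone 4 (not isolated), via bromo dione 5 (not isolated)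
Conditions: N-bromosuccinimide (1.05 equiv), MeOH, 0 °C to rt; then aq. Na2SO3, rt
Reagents that add atoms: none
Why: Halogenative deacylation: bromination at the central carbon makes the triketone non-enolisable, methanol then removes the exocyclic acetyl group by retro-Claisen cleavage (the ring carbonyls are a vinylogous ester and a neopentyl ketone), and sulfite reduces the positive-bromine C–Br bond, all without acid that could hydrolyse the enol ether.

**Step 3**
Reactants: 6 5-methoxy-4,6,6-trimethylcyclohex-4-ene-1,3-dione; 7 (E)-4-methylpent-2-enal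
Product: 8 (3S)-3-(4-methoxy-3,5,5-trimethyl-2,6-dioxocyclohex-3-en-1-yl)-4-methylpentanal (obtained and used as its equilibrating cyclic hemiacetals)
Conditions: (S)-2-[diphenyl(trimethylsilyloxy)methyl]pyrrolidine (10 mol %), 7 (1.5 equiv), CH2Cl2, 0 °C to rt
Reagents that add atoms: (E)-4-methylpent-2-enal, CC(C)/C=C/C=O
Why: Iminium-catalysed Michael addition/hemiacetalisation: the CPh2(OSiMe3) group shields one face of the E-iminium ion, so the dione carbon adds to the open face of the β-carbon and sets the isopropyl-bearing centre as S (the same facial sense as nitromethane or malonate additions with this catalyst).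

**Step 4**
Reactants: 9 6-methylhept-5-en-2-one; 10 N-phenylbis(trifluoromethanesulfonimide)
Product: 12 6-methylhepta-1,5-dien-2-yl trifluoromethanesulfonate, via lithium enolate 11 (not isolated)
Conditions: LiN(i-Pr)2 (1.1 equiv), THF, −78 °C; then PhNTf2, −78 °C to 0 °C; cold 1 M HCl work-up
Reagents that add atoms: N-phenylbis(trifluoromethanesulfonimide), O=S(=O)(N(c1ccccc1)S(=O)(=O)C(F)(F)F)C(F)(F)F
Why: Kinetic deprotonation of the methyl ketone at the methyl group and O-triflation of the terminal enolate give the 2-substituted vinyl triflate (minor internal isomers removed by chromatography).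

**Step 5**
Reactants: 12 6-methylhepta-1,5-dien-2-yl trifluoromethanesulfonate; 13 triphenylphosphine
Product: 14 (6-methylhepta-1,5-dien-2-yl)triphenylphosphonium trifluoromethanesulfonate
Conditions: Pd(PPh3)4 (2 mol %), THF, 65 °C
Reagents that add atoms: triphenylphosphine, c1ccc(cc1)P(c1ccccc1)c1ccccc1
Why: Zerovalent-palladium-catalysed C–P coupling of a vinyl triflate with PPh3 (oxidative addition, then reductive elimination of the phosphonium salt); the trisubstituted alkene is inert.

**Step 6**
Reactants: 8 (3S)-3-(4-methoxy-3,5,5-trimethyl-2,6-dioxocyclohex-3-en-1-yl)-4-methylpentanal; 14 (6-methylhepta-1,5-dien-2-yl)triphenylphosphonium trifluoromethanesulfonate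
Product: 17 (6R,11S)-3-methoxy-2,4,4-trimethyl-8-(4-methylpent-3-en-1-yl)-11-(propan-2-yl)spiro[5.5]undeca-2,8-diene-1,5-dione, via potassium enolate 15 (not isolated), via phosphorus ylide 16 (not isolated)
Conditions: KOt-Bu (1.0 equiv), 18-crown-6 (1.0 equiv), THF–DMF (4:1), −20 °C; then 14 (1.2 equiv), −20 °C to 50 °C
Reagents that add atoms: (6-methylhepta-1,5-dien-2-yl)triphenylphosphonium trifluoromethanesulfonate, C=C(CCC=C(C)C)[P+](c1ccccc1)(c1ccccc1)c1ccccc1.[O-]S(=O)(=O)C(F)(F)F
Why: Schweizer-type Michael addition/intramolecular Wittig spiroannulation: the dione carbon of 15 attacks the CH2 terminus of 14 (the ketone's α-methyl carbon made electrophilic, so two innately nucleophilic α-carbons are joined) anti to the isopropyl group in the A(1,3)-minimised rotamer whose C–H eclipses the more charged, ion-paired oxygen next to CMe2, giving the R spiro centre, and ylide 16 (the former ketone carbon, now a donor) closes ring B on the aldehyde with the alkene fixed at C8=C9.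

## Compound list

1 | 1-(2,6-dihydroxy-4-methoxyphenyl)ethan-1-one | CC(=O)c1c(O)cc(OC)cc1O | starting material
2 | iodomethane | CI | starting material
3 | 2-acetyl-5-methoxy-4,6,6-trimethylcyclohex-4-ene-1,3-dione (enolised) | CC(=O)C1C(=O)C(C)=C(OC)C(C)(C)C1=O | intermediate
4 | 2-acetyl-2-bromo-5-methoxy-4,6,6-trimethylcyclohex-4-ene-1,3-dione (bromo triketone) | CC(=O)C1(Br)C(=O)C(C)=C(OC)C(C)(C)C1=O | intermediate (not isolated)
5 | 2-bromo-5-methoxy-4,6,6-trimethylcyclohex-4-ene-1,3-dione (bromo dione) | COC1=C(C)C(=O)C(Br)C(=O)C1(C)C | intermediate (not isolated)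
6 | 5-methoxy-4,6,6-trimethylcyclohex-4-ene-1,3-dione | COC1=C(C)C(=O)CC(=O)C1(C)C | intermediate
7 | (E)-4-methylpent-2-enal | CC(C)/C=C/C=O | starting material
8 | (3S)-3-(4-methoxy-3,5,5-trimethyl-2,6-dioxocyclohex-3-en-1-yl)-4-methylpentanal (open form of the hemiacetals) | COC1=C(C)C(=O)C([C@@H](CC=O)C(C)C)C(=O)C1(C)C | intermediate
9 | 6-methylhept-5-en-2-one | CC(=O)CCC=C(C)C | starting material
10 | N-phenylbis(trifluoromethanesulfonimide) | O=S(=O)(N(c1ccccc1)S(=O)(=O)C(F)(F)F)C(F)(F)F | starting material
11 | lithium 6-methylhepta-1,5-dien-2-olate (lithium enolate) | [Li+].[O-]C(=C)CCC=C(C)C | intermediate (not isolated)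
12 | 6-methylhepta-1,5-dien-2-yl trifluoromethanesulfonate | C=C(OS(=O)(=O)C(F)(F)F)CCC=C(C)C | intermediate
13 | triphenylphosphine | c1ccc(cc1)P(c1ccccc1)c1ccccc1 | starting material
14 | (6-methylhepta-1,5-dien-2-yl)triphenylphosphonium trifluoromethanesulfonate | C=C(CCC=C(C)C)[P+](c1ccccc1)(c1ccccc1)c1ccccc1.[O-]S(=O)(=O)C(F)(F)F | intermediate
15 | potassium enolate of 8, open aldehyde form (potassium enolate) | [K+].COC1=C(C)C(=O)C([C@@H](CC=O)C(C)C)=C([O-])C1(C)C | intermediate (not isolated)
16 | (R)-configured Michael adduct bearing the C(=PPh3) ylide and the (S)-aldehyde side chain (phosphorus ylide) | COC1=C(C)C(=O)[C@@](CC(CCC=C(C)C)=P(c2ccccc2)(c2ccccc2)c2ccccc2)([C@@H](CC=O)C(C)C)C(=O)C1(C)C | intermediate (not isolated)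
17 | (6R,11S)-3-methoxy-2,4,4-trimethyl-8-(4-methylpent-3-en-1-yl)-11-(propan-2-yl)spiro[5.5]undeca-2,8-diene-1,5-dione | COC1=C(C)C(=O)[C@]2(CC(CCC=C(C)C)=CC[C@H]2C(C)C)C(=O)C1(C)C | target

## Step count and risks

Total steps: 6. Longest linear sequence: 4 (steps 1, 2, 3, 6); steps 4 and 5 make the second fragment.

**Most likely to fail, 1: step 6.** The nucleophilic carbon carries a branched substituent, and the spiro centre is set only by the rotamer preference described. The two carbonyl flanks differ little, so I expect a modest ratio, with the 6S epimer to be removed by chromatography. O-alkylation is reversible and could only close an eight-membered ring, so it should not divert material.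

Fallback, from 8 (with 12), back at 17: Nozaki–Hiyama–Kishi coupling of the aldehyde form of 8 with vinyl triflate 12 (CrCl2, NiCl2 cat., DMF) gives the allylic alcohol 2-[(3S)-5-hydroxy-2,10-dimethyl-6-methylideneundec-9-en-3-yl]-5-methoxy-4,6,6-trimethylcyclohex-4-ene-1,3-dione F1. Equilibrating acid-catalysed cyclodehydration (pyridinium p-toluenesulfonate, benzene, 60 °C) closes an enol oxygen onto the allylic position. From the resulting mixture the trans pyran (2S,4S)-7-methoxy-6,6,8-trimethyl-2-(6-methylhepta-1,5-dien-2-yl)-4-(propan-2-yl)-3,4-dihydro-2H-chromen-5(6H)-one F2 is separated as a constitutional isomer, and the rest is returned to the acid. Heating F2 (xylene, 150 °C) gives 17 by a [3,3] Claisen shift that delivers the allyl terminus to the face of the enol ether carbon on which the alkenyl group sits, so the spiro centre is set stereospecifically.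

**Most likely to fail, 2: step 3.** The β-branched aliphatic enal may react slowly, and retro-Michael erosion of the enantiomeric excess is possible.

Fallback, from 6 (with 7), back at 8: oxidative N-heterocyclic carbene catalysis (chiral aminoindanol-derived triazolium salt in the enantiomeric form that gives 4S, amine base, 3,3',5,5'-tetra-tert-butyldiphenoquinone, toluene). This proceeds through the α,β-unsaturated acyl azolium to the enol δ-lactone (4S)-7-methoxy-6,6,8-trimethyl-4-(propan-2-yl)-3,4-dihydro-2H-chromene-2,5(6H)-dione F3, which often crystallises to high enantiopurity. (i-Bu)2AlH (1.0 equiv, CH2Cl2, −78 °C) then reduces the enol lactone to lactol 8.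

**Most likely to fail, 3: step 2.** N-bromosuccinimide could attack the enol ether, or methanol could open the ring instead of removing the acetyl group.

Fallback, from 3, back at 6: acid-catalysed retro-Claisen solvolysis in methanol (HCl in MeOH, 60 °C), where the methoxy enol ether can only exchange with solvent, gives the bis(enol ether) 3,5-dimethoxy-2,4,4-trimethylcyclohexa-2,5-dien-1-one F4. Brief treatment with 0.5 M aq. HCl in THF at rt then hydrolyses only the less hindered enol ether (the one next to CH) to give 6.

## Further compounds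

F1 | step 6 | 2-[(3S)-5-hydroxy-2,10-dimethyl-6-methylideneundec-9-en-3-yl]-5-methoxy-4,6,6-trimethylcyclohex-4-ene-1,3-dione (carbinol epimers) | COC1=C(C)C(=O)C([C@@H](CC(O)C(=C)CCC=C(C)C)C(C)C)C(=O)C1(C)C
F2 | step 6 | (2S,4S)-7-methoxy-6,6,8-trimethyl-2-(6-methylhepta-1,5-dien-2-yl)-4-(propan-2-yl)-3,4-dihydro-2H-chromen-5(6H)-one | COC1=C(C)C2=C(C(=O)C1(C)C)[C@H](C(C)C)C[C@H](O2)C(=C)CCC=C(C)C
F3 | step 3 | (4S)-7-methoxy-6,6,8-trimethyl-4-(propan-2-yl)-3,4-dihydro-2H-chromene-2,5(6H)-dione | COC1=C(C)C2=C(C(=O)C1(C)C)[C@H](C(C)C)CC(=O)O2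
F4 | step 2 | 3,5-dimethoxy-2,4,4-trimethylcyclohexa-2,5-dien-1-one | COC1=CC(=O)C(C)=C(OC)C1(C)C
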